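The plan forms the naphthalene ring bonded to isoquinoline C5 only after both aryl units are linked through an sp3 carbon. The key step exploits the para relationship in that ring between the biaryl carbon C1 and the oxygen-bearing C4: C1 is the methylene carbon of a diarylmethane, C2 and C3 come from methyl acrylate, and C4 is an ortho ester carbonyl. A single anionic Michael–Dieckmann annulation makes C1–C2 and C3–C4 and closes ring C1–C2–C3–C4–C4a–C8a as a tetralone; decarboxylation, dehydrogenation and O-methylation then reveal the hindered axis. The precursor is a methyl 2-(arylmethyl)-6-methoxy-4-methylbenzoate in which the aryl group is the finished cis-N-methyl tetrahydroisoquinoline.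

Key step: step 9

Assumption: the target SMILES fixes C1 as R and C3 as S but gives no sense for the biaryl axis, so the route is planned for these two centres and the two rotamers about the axis, which arise in step 11, are carried together (they are diastereomers and could be separated by chromatography if one is wanted).

**Step 1**
Reactants: 1 1-bromo-3,5-dimethoxybenzene; 2 (R)-propylene oxide
Product: 4 (R)-1-(3,5-dimethoxyphenyl)propan-2-ol, via aryl Grignard reagent 3 (not isolated)
Conditions: Mg, THF, reflux; then CuI (10 mol %), 2, −30 °C to 0 °C; H2O work-up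
Reagents that add atoms: none
Why: Copper-catalysed SN2 opening of the epoxide by the aryl Grignard reagent should occur at the unsubstituted carbon, so the stereocentre of 2 is not touched and stays R.

**Step 2**
Reactants: 4 (R)-1-(3,5-dimethoxyphenyl)propan-2-ol
Product: 5 1-[(S)-2-azidopropyl]-3,5-dimethoxybenzene
Conditions: PPh3, DIAD, (PhO)2P(O)N3, THF, 0 °C to rt
Reagents that add atoms: diphenylphosphoryl azide, [N-]=[N+]=NP(=O)(Oc1ccccc1)Oc1ccccc1
Why: Mitsunobu azidation displaces the activated secondary alcohol by SN2 with clean inversion, which turns the R carbinol into the S azide needed for C3.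

**Step 3**
Reactants: 5 1-[(S)-2-azidopropyl]-3,5-dimethoxybenzene
Product: 7 N-[(S)-1-(3,5-dimethoxyphenyl)propan-2-yl]acetamide, via primary amine 6 (not isolated)
Conditions: H2 (1 atm), 10% Pd/C, Ac2O, EtOAc, rt
Reagents that add atoms: acetic anhydride, CC(=O)OC(C)=O
Why: Catalytic hydrogenolysis of the azide gives the amine, which is acetylated as it forms, and neither event involves the stereocentre.

**Step 4**
Reactants: 7 N-[(S)-1-(3,5-dimethoxyphenyl)propan-2-yl]acetamide
Product: 8 (S)-6,8-dimethoxy-1,3-dimethyl-3,4-dihydroisoquinoline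
Conditions: POCl3, MeCN, reflux; aqueous work-up
Reagents that add atoms: none
Why: Bischler–Napieralski cyclodehydration should be easy because the ring position attacked is ortho to one methoxy group and para to the other, and the two candidate positions are equivalent by symmetry.

**Step 5**
Reactants: 8 (S)-6,8-dimethoxy-1,3-dimethyl-3,4-dihydroisoquinoline
Product: 10 (1R,3S)-6,8-dimethoxy-1,2,3-trimethyl-1,2,3,4-tetrahydroisoquinoline, via secondary amine 9 (not isolated)
Conditions: NaBH4, MeOH, 0 °C; then 37% aq. HCHO (excess), rt; NaBH4, 0 °C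
Reagents that add atoms: formaldehyde, C=O
Why: Borohydride reduction of the cyclic imine delivers hydride to C1 from the face opposite the C3 methyl group, which sets C1 as R (1,3-cis), and reductive amination with formaldehyde in the same flask then methylates nitrogen.

**Step 6**
Reactants: 10 (1R,3S)-6,8-dimethoxy-1,2,3-trimethyl-1,2,3,4-tetrahydroisoquinoline
Product: 11 (1R,3S)-5-bromo-6,8-dimethoxy-1,2,3-trimethyl-1,2,3,4-tetrahydroisoquinoline
Conditions: Br2 (1.0 equiv), AcOH, rt
Reagents that add atoms: bromine, BrBr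
Why: Electrophilic aromatic bromination should go to C5 (ortho to the 6-methoxy and para to the 8-methoxy group) and not to C7, which is flanked by two methoxy groups, while the acid keeps the amine protonated and safe from oxidation.

**Step 7**
Reactants: 12 3,5-dimethylanisole
Product: 14 methyl 2-methoxy-4,6-dimethylbenzoate, via aryllithium 13 (not isolated)
Conditions: n-BuLi, TMEDA, Et2O, 0 °C to rt; then added to ClCO2Me (excess), THF, −78 °C
Reagents that add atoms: methyl chloroformate, COC(Cl)=O
Why: Methoxy-directed ortho-lithiation can only occur at the two equivalent positions next to the methoxy group, and inverse quench with the chloroformate gives a doubly ortho-substituted ester that resists a second addition.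

**Step 8**
Reactants: 14 methyl 2-methoxy-4,6-dimethylbenzoate; 11 (1R,3S)-5-bromo-6,8-dimethoxy-1,2,3-trimethyl-1,2,3,4-tetrahydroisoquinoline
Product: 17 methyl 2-{[(1R,3S)-6,8-dimethoxy-1,2,3-trimethyl-1,2,3,4-tetrahydroisoquinolin-5-yl]methyl}-6-methoxy-4-methylbenzoate, via lithiated toluate 15 (not isolated), via benzylic zinc chloride 16 (not isolated)
Conditions: 14 (1.3 equiv), LiN(iPr)2, THF, −78 °C; ZnCl2, −78 °C to 0 °C; then 11, Pd(OAc)2 (3 mol %), SPhos (6 mol %), THF, 60 °C
Reagents that add atoms: none
Why: Ester-directed lateral lithiation takes the ortho methyl group, exchange to zinc gives a benzylic zinc reagent that tolerates the ester, and Negishi coupling with a dialkylbiarylphosphine palladium catalyst is suited to an electron-rich aryl bromide with two ortho substituents.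

**Step 9**
Reactants: 17 methyl 2-{[(1R,3S)-6,8-dimethoxy-1,2,3-trimethyl-1,2,3,4-tetrahydroisoquinolin-5-yl]methyl}-6-methoxy-4-methylbenzoate; 18 methyl acrylate
Product: 21 methyl 4-[(1R,3S)-6,8-dimethoxy-1,2,3-trimethyl-1,2,3,4-tetrahydroisoquinolin-5-yl]-8-methoxy-6-methyl-1-oxo-1,2,3,4-tetrahydronaphthalene-2-carboxylate (mixture at C2 and C4 of the new ring), via lithiated diarylmethane 19 (not isolated), via Michael adduct enolate 20 (not isolated)
Conditions: LiN(iPr)2 (1.2 equiv), THF, −78 °C; 18 (1.05 equiv, slow addition), −78 °C to 0 °C; AcOH quench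
Reagents that add atoms: none
Why: LiN(iPr)2 removes a proton from the diarylmethylene carbon of 17 to give anion 19, an ortho-quinodimethane-type ester dienolate, which adds in a 1,4-manner to methyl acrylate (naphthalene C1–C2); the ester enolate 20 so formed attacks the neighbouring benzoate carbonyl (C3–C4), and loss of methoxide leaves the stabilised keto ester enolate, protonated on quench. The closest known reaction is the toluate-anion Michael–Dieckmann annulation (Staunton–Weinreb annulation) of ortho-toluates with acrylates to 2-carboalkoxy-1-tetralones, of which the diarylmethyl anion is a more hindered and more stabilised member. The one ring formed closes by a 6-exo-trig Dieckmann condensation. The two new stereocentres (tetralone C2 and C4) are not controlled and need not be, since C2 is enolisable and both become sp2 carbons in step 11, while C1 and C3 of the isoquinoline carry no acidic hydrogen and are untouched. The step needs site-selective deprotonation, which the double benzylic activation and the coordinating ortho ester should secure over the 4-methyl group (whose anion could not cyclise in any case), and 1,4- over 1,2-addition, which the soft hindered anion and the low temperature favour.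

**Step 10**
Reactants: 21 keto ester from step 9
Product: 22 4-[(1R,3S)-6,8-dimethoxy-1,2,3-trimethyl-1,2,3,4-tetrahydroisoquinolin-5-yl]-8-methoxy-6-methyl-3,4-dihydronaphthalen-1(2H)-one (mixture at C4)
Conditions: LiCl, DMSO, H2O, 140 °C
Reagents that add atoms: none
Why: Krapcho dealkoxycarbonylation removes the methyl ester of a β-keto ester under neutral conditions that leave the aryl ethers and the tertiary amine alone.

**Step 11**
Reactants: 22 tetralone from step 10
Product: 24 4-[(1R,3S)-6,8-dimethoxy-1,2,3-trimethyl-1,2,3,4-tetrahydroisoquinolin-5-yl]-8-methoxy-6-methylnaphthalen-1-ol (both rotamers about the new axis), via keto sulfoxide 23 (not isolated)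
Conditions: NaH (2.2 equiv), PhS(O)OMe (1.2 equiv), THF, 0 °C to rt; AcOH; then toluene, 100 °C
Reagents that add atoms: none
Why: Sulfinylation of the ketone enolate at C2 followed by thermal syn-elimination of benzenesulfenic acid introduces the C2–C3 double bond, and enolisation toward the doubly benzylic C4 then gives the naphthol without any electrophilic halogen or oxidant that could attack the dimethoxyarene or the amine.

**Step 12**
Reactants: 24 naphthol from step 11
Product: 25 (1R,3S)-5-(4,5-dimethoxy-7-methylnaphthalen-1-yl)-6,8-dimethoxy-1,2,3-trimethyl-1,2,3,4-tetrahydroisoquinoline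
Conditions: Me3SiCHN2, iPr2NEt, MeCN/MeOH, rt
Reagents that add atoms: trimethylsilyldiazomethane, C[Si](C)(C)C=[N+]=[N-]
Why: O-Methylation with trimethylsilyldiazomethane needs an acidic O–H to generate the methylating species, so the naphthol is methylated while the tertiary amine cannot be quaternised.

**Compound list**

1 | 1-bromo-3,5-dimethoxybenzene | COc1cc(Br)cc(OC)c1 | starting material
2 | (R)-propylene oxide | C[C@@H]1CO1 | starting material
3 | (3,5-dimethoxyphenyl)magnesium bromide | COc1cc([Mg]Br)cc(OC)c1 | intermediate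
4 | (R)-1-(3,5-dimethoxyphenyl)propan-2-ol | C[C@@H](O)Cc1cc(OC)cc(OC)c1 | intermediate
5 | 1-[(S)-2-azidopropyl]-3,5-dimethoxybenzene | C[C@H](N=[N+]=[N-])Cc1cc(OC)cc(OC)c1 | intermediate
6 | (S)-1-(3,5-dimethoxyphenyl)propan-2-amine | C[C@H](N)Cc1cc(OC)cc(OC)c1 | intermediate
7 | N-[(S)-1-(3,5-dimethoxyphenyl)propan-2-yl]acetamide | CC(=O)N[C@@H](C)Cc1cc(OC)cc(OC)c1 | intermediate
8 | (S)-6,8-dimethoxy-1,3-dimethyl-3,4-dihydroisoquinoline | COc1cc(OC)c2c(c1)C[C@H](C)N=C2C | intermediate
9 | (1R,3S)-6,8-dimethoxy-1,3-dimethyl-1,2,3,4-tetrahydroisoquinoline | COc1cc(OC)c2c(c1)C[C@H](C)N[C@@H]2C | intermediate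
10 | (1R,3S)-6,8-dimethoxy-1,2,3-trimethyl-1,2,3,4-tetrahydroisoquinoline | COc1cc(OC)c2c(c1)C[C@H](C)N(C)[C@@H]2C | intermediate
11 | (1R,3S)-5-bromo-6,8-dimethoxy-1,2,3-trimethyl-1,2,3,4-tetrahydroisoquinoline | COc1cc(OC)c2c(c1Br)C[C@H](C)N(C)[C@@H]2C | intermediate
12 | 3,5-dimethylanisole | COc1cc(C)cc(C)c1 | starting material
13 | (2-methoxy-4,6-dimethylphenyl)lithium | [Li]c1c(OC)cc(C)cc1C | intermediate
14 | methyl 2-methoxy-4,6-dimethylbenzoate | COC(=O)c1c(C)cc(C)cc1OC | intermediate
15 | [3-methoxy-2-(methoxycarbonyl)-5-methylbenzyl]lithium (drawn C-lithiated) | [Li]Cc1cc(C)cc(OC)c1C(=O)OC | intermediate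
16 | [3-methoxy-2-(methoxycarbonyl)-5-methylbenzyl]zinc chloride | Cl[Zn]Cc1cc(C)cc(OC)c1C(=O)OC | intermediate
17 | methyl 2-{[(1R,3S)-6,8-dimethoxy-1,2,3-trimethyl-1,2,3,4-tetrahydroisoquinolin-5-yl]methyl}-6-methoxy-4-methylbenzoate | COC(=O)c1c(OC)cc(C)cc1Cc1c(OC)cc(OC)c2c1C[C@H](C)N(C)[C@@H]2C | intermediate
18 | methyl acrylate | C=CC(=O)OC | starting material
19 | 17 lithiated at the diarylmethine carbon | COC(=O)c1c(OC)cc(C)cc1C([Li])c1c(OC)cc(OC)c2c1C[C@H](C)N(C)[C@@H]2C | intermediate
20 | lithium enolate of methyl 2-{1-[(1R,3S)-6,8-dimethoxy-1,2,3-trimethyl-1,2,3,4-tetrahydroisoquinolin-5-yl]-4-methoxy-4-oxobutyl}-6-methoxy-4-methylbenzoate | COC(O[Li])=CCC(c1cc(C)cc(OC)c1C(=O)OC)c1c(OC)cc(OC)c2c1C[C@H](C)N(C)[C@@H]2C | intermediate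
21 | methyl 4-[(1R,3S)-6,8-dimethoxy-1,2,3-trimethyl-1,2,3,4-tetrahydroisoquinolin-5-yl]-8-methoxy-6-methyl-1-oxo-1,2,3,4-tetrahydronaphthalene-2-carboxylate | COC(=O)C1CC(c2c(OC)cc(OC)c3c2C[C@H](C)N(C)[C@@H]3C)c2cc(C)cc(OC)c2C1=O | intermediate
22 | 4-[(1R,3S)-6,8-dimethoxy-1,2,3-trimethyl-1,2,3,4-tetrahydroisoquinolin-5-yl]-8-methoxy-6-methyl-3,4-dihydronaphthalen-1(2H)-one | O=C1CCC(c2c(OC)cc(OC)c3c2C[C@H](C)N(C)[C@@H]3C)c2cc(C)cc(OC)c21 | intermediate
23 | 4-[(1R,3S)-6,8-dimethoxy-1,2,3-trimethyl-1,2,3,4-tetrahydroisoquinolin-5-yl]-8-methoxy-6-methyl-2-(phenylsulfinyl)-3,4-dihydronaphthalen-1(2H)-one | O=C1C(S(=O)c2ccccc2)CC(c2c(OC)cc(OC)c3c2C[C@H](C)N(C)[C@@H]3C)c2cc(C)cc(OC)c21 | intermediate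
24 | 4-[(1R,3S)-6,8-dimethoxy-1,2,3-trimethyl-1,2,3,4-tetrahydroisoquinolin-5-yl]-8-methoxy-6-methylnaphthalen-1-ol | Oc1ccc(-c2c(OC)cc(OC)c3c2C[C@H](C)N(C)[C@@H]3C)c2cc(C)cc(OC)c12 | intermediate
25 | (1R,3S)-5-(4,5-dimethoxy-7-methylnaphthalen-1-yl)-6,8-dimethoxy-1,2,3-trimethyl-1,2,3,4-tetrahydroisoquinoline | COc1cc(OC)c2c(c1-c1ccc(OC)c3c(OC)cc(C)cc13)C[C@H](C)N(C)[C@@H]2C | target

**Step count and risk**

Total step count: 12. Longest linear sequence: 11 steps (steps 1–6, then 8–12); step 7 is a one-step branch.

Steps most likely to fail: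

1. Step 9. Deprotonation at the crowded methylene carbon may be slow or reversible. The hindered anion may also add to the acrylate more slowly than the acrylate is consumed by anionic oligomerisation, or the adduct may be protonated before the ring closes. The fallback builds the naphthalene first and makes the aryl–aryl bond by cross-coupling; it sets out from toluate 14 and bromide 11 and comes back to the route at target 25. The unhindered anion 15 of 14 (LiN(iPr)2, THF, −78 °C) and methyl acrylate 18 should give methyl 8-methoxy-6-methyl-1-oxo-1,2,3,4-tetrahydronaphthalene-2-carboxylate F1. LiCl in wet DMSO at 140 °C should then give 8-methoxy-6-methyl-3,4-dihydronaphthalen-1(2H)-one F2, and dehydrogenation over Pd/C in refluxing p-cymene should give 8-methoxy-6-methylnaphthalen-1-ol F3. N-Bromosuccinimide in MeCN at −20 °C should brominate para to the hydroxyl group to give 4-bromo-8-methoxy-6-methylnaphthalen-1-ol F4, and MeI with K2CO3 in acetone should give 1-bromo-4,5-dimethoxy-7-methylnaphthalene F5. Borylation with bis(pinacolato)diboron, PdCl2(dppf) and KOAc in dioxane should give 2-(4,5-dimethoxy-7-methylnaphthalen-1-yl)-4,4,5,5-tetramethyl-1,3,2-dioxaborolane F6. Suzuki–Miyaura coupling of F6 with 11 (Pd(OAc)2, SPhos, K3PO4, toluene/H2O, 100 °C) should then give 25. This moves the risk to a hindered biaryl coupling.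

2. Step 8. The lithiated toluate may condense with its own ester before exchange to zinc, or oxidative addition into the electron-rich, doubly ortho-substituted bromide may lag so that the zinc reagent is lost by protonation. The fallback inverts the polarity of the two partners; it sets out from 14 and 11 and comes back at 17. Anion 15 added to C2Cl6 in THF at −78 °C should give methyl 2-(chloromethyl)-6-methoxy-4-methylbenzoate F7. Bromine–lithium exchange on 11 (n-BuLi, THF, −78 °C) should give [(1R,3S)-6,8-dimethoxy-1,2,3-trimethyl-1,2,3,4-tetrahydroisoquinolin-5-yl]lithium F8, which ZnCl2 converts into [(1R,3S)-6,8-dimethoxy-1,2,3-trimethyl-1,2,3,4-tetrahydroisoquinolin-5-yl]zinc chloride F9. Negishi coupling of F9 with the easily activated benzylic chloride F7 (Pd(OAc)2, SPhos, THF, 50 °C) should give 17.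

3. Step 11. Sulfinylation may stop short, or the sulfenic acid released on heating may be captured by the electron-rich naphthol. The fallback is a Saegusa–Ito dehydrogenation; it sets out from 22 and comes back at 24. Me3SiOTf and Et3N in CH2Cl2 at 0 °C should give {[4-((1R,3S)-6,8-dimethoxy-1,2,3-trimethyl-1,2,3,4-tetrahydroisoquinolin-5-yl)-8-methoxy-6-methyl-3,4-dihydronaphthalen-1-yl]oxy}trimethylsilane F10. Pd(OAc)2 (1.1 equiv) in MeCN at rt should then give the C2–C3 unsaturated ketone by β-hydride elimination, and this tautomerises to 24.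

**Further compounds**

F1 | step 9 | methyl 8-methoxy-6-methyl-1-oxo-1,2,3,4-tetrahydronaphthalene-2-carboxylate | COC(=O)C1CCc2cc(C)cc(OC)c2C1=O
F2 | step 9 | 8-methoxy-6-methyl-3,4-dihydronaphthalen-1(2H)-one | O=C1CCCc2cc(C)cc(OC)c21
F3 | step 9 | 8-methoxy-6-methylnaphthalen-1-ol | Oc1cccc2cc(C)cc(OC)c12
F4 | step 9 | 4-bromo-8-methoxy-6-methylnaphthalen-1-ol | Oc1ccc(Br)c2cc(C)cc(OC)c12
F5 | step 9 | 1-bromo-4,5-dimethoxy-7-methylnaphthalene | COc1ccc(Br)c2cc(C)cc(OC)c12
F6 | step 9 | 2-(4,5-dimethoxy-7-methylnaphthalen-1-yl)-4,4,5,5-tetramethyl-1,3,2-dioxaborolane | COc1ccc(B2OC(C)(C)C(C)(C)O2)c2cc(C)cc(OC)c12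
F7 | step 8 | methyl 2-(chloromethyl)-6-methoxy-4-methylbenzoate | COC(=O)c1c(CCl)cc(C)cc1OC
F8 | step 8 | [(1R,3S)-6,8-dimethoxy-1,2,3-trimethyl-1,2,3,4-tetrahydroisoquinolin-5-yl]lithium | COc1cc(OC)c2c(c1[Li])C[C@H](C)N(C)[C@@H]2C
F9 | step 8 | [(1R,3S)-6,8-dimethoxy-1,2,3-trimethyl-1,2,3,4-tetrahydroisoquinolin-5-yl]zinc chloride | COc1cc(OC)c2c(c1[Zn]Cl)C[C@H](C)N(C)[C@@H]2C
F10 | step 11 | {[4-((1R,3S)-6,8-dimethoxy-1,2,3-trimethyl-1,2,3,4-tetrahydroisoquinolin-5-yl)-8-methoxy-6-methyl-3,4-dihydronaphthalen-1-yl]oxy}trimethylsilane | C[Si](C)(C)OC1=CCC(c2c(OC)cc(OC)c3c2C[C@H](C)N(C)[C@@H]3C)c2cc(C)cc(OC)c21
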